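**Retrosynthetic overview**
1. The target (12) ⇒ chromene‑phloroglucinol 10 + 2‑methylene‑1,3‑dione 11: the last step makes the C6(chromene)–CH2 bond by intermolecular Michael addition, with 11 released in situ from Mannich base 5.
2. 5 ⇒ butyrylfilicinic acid 4 (Mannich aminomethylation at its only free carbon) ⇒ butyrylphloroglucinol 3 (dearomatising gem‑C‑dimethylation).
3. 10 ⇒ 3 by 4‑O‑TIPS protection (6), prenal condensation/oxa‑6π electrocyclisation (9) and desilylation; the blocked 4‑OH forces pyran closure onto a ketone‑flanking OH, giving the 8‑acyl isomer.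
4. 3 ⇒ phloroglucinol 1 + butanoyl chloride 2 (Friedel–Crafts acylation).
5. Ring order: both carbocycles come from phloroglucinol (one is dearomatised to the cyclohexadienone in step 2); the 2H‑pyran ring is formed in step 5; the two halves are joined last.

Assumption: the target has no stereocentre and no stereogenic double bond, so it is achiral and no stereocontrol is needed; polyketo compounds are drawn as the enol tautomers of the given SMILES.

**Step 1**
Reactants: 1 phloroglucinol (benzene‑1,3,5‑triol); 2 butanoyl chloride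
Product: 3 1‑(2,4,6‑trihydroxyphenyl)butan‑1‑one (butyrylphloroglucinol)
Conditions: AlCl3 (3.5 equiv), PhNO2/CH2Cl2, 0 → 45 °C; then ice/aq. HCl
Reagents that add atoms: none
Why: Friedel–Crafts C‑acylation of the threefold‑symmetric, highly activated triol gives one mono‑ketone, because the AlCl3‑chelated acyl group deactivates the ring toward a second acylation.

**Step 2**
Reactants: 3 1‑(2,4,6‑trihydroxyphenyl)butan‑1‑one
Product: 4 2‑butanoyl‑3,5‑dihydroxy‑6,6‑dimethylcyclohexa‑2,4‑dien‑1‑one (butyrylfilicinic acid)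
Conditions: NaOMe (4 equiv), MeI (2.5 equiv), MeOH, 0 °C → rt; then aq. HCl, chromatography/crystallisation
Reagents that add atoms: iodomethane, CI
Why: Dearomatising double C‑methylation (enolate C‑alkylation) of the phloroglucinol polyanion, in which the second MeI enters at the already methylated carbon to give the quaternary CMe2 of the vinylogous acid.

**Step 3**
Reactants: 4 butyrylfilicinic acid
Product: 5 2‑butanoyl‑4‑[(dimethylamino)methyl]‑3,5‑dihydroxy‑6,6‑dimethylcyclohexa‑2,4‑dien‑1‑one (isolated as the enolate/ammonium zwitterion)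
Conditions: CH2(NMe2)2 (1.5 equiv), CH2Cl2, 0 °C → rt, 4 added slowly to the aminal; evaporate, triturate with Et2O
Reagents that add atoms: bis(dimethylamino)methane, CN(C)CN(C)C
Why: Mannich reaction in which the acidic triketone (pKa about 4–5) ionises the aminal to Me2N+=CH2 and captures it at its only free enolic carbon, while excess aminal and inverse addition suppress the methylene‑bis homodimer.

**Step 4**
Reactants: 3 1‑(2,4,6‑trihydroxyphenyl)butan‑1‑one
Product: 6 1‑{2,6‑dihydroxy‑4‑[tri(propan‑2‑yl)silyloxy]phenyl}butan‑1‑one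
Conditions: TIPSCl (1.05 equiv), imidazole (2.2 equiv), DMF, 0 °C
Reagents that add atoms: chlorotri(propan‑2‑yl)silane (TIPSCl), CC(C)[Si](Cl)(C(C)C)C(C)C
Why: Selective O‑silylation of the 4‑OH, the most acidic and the only non‑chelated, unhindered hydroxyl, by the bulky silyl chloride.

**Step 5**
Reactants: 6 1‑{2,6‑dihydroxy‑4‑[tri(propan‑2‑yl)silyloxy]phenyl}butan‑1‑one; 7 3‑methylbut‑2‑enal (prenal, 1.5 equiv)
Product: 9 1‑{7‑hydroxy‑2,2‑dimethyl‑5‑[tri(propan‑2‑yl)silyloxy]‑2H‑chromen‑8‑yl}butan‑1‑one, via ortho‑quinone methide 8 (not isolated)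
Conditions: ethylenediammonium diacetate (20 mol %), toluene, reflux
Reagents that add atoms: none
Why: Knoevenagel‑type condensation at the free ring carbon gives oxatriene 8, which closes by oxa‑6π electrocyclisation (formal [3+3] chromenylation), and since only ketone‑flanking OH groups are free, only the 8‑acyl‑2H‑chromene can form.

**Step 6**
Reactants: 9 1‑{7‑hydroxy‑2,2‑dimethyl‑5‑[tri(propan‑2‑yl)silyloxy]‑2H‑chromen‑8‑yl}butan‑1‑one
Product: 10 1‑(5,7‑dihydroxy‑2,2‑dimethyl‑2H‑chromen‑8‑yl)butan‑1‑one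
Conditions: TBAF (1.1 equiv), AcOH (1.1 equiv), THF, 0 °C
Reagents that add atoms: none
Why: Buffered fluoride desilylation of the aryl silyl ether is fast and leaves the acid‑sensitive chromene alkene and the aryl ketone untouched.

**Step 7**
Reactants: 5 Mannich base of butyrylfilicinic acid (1.0 equiv, added in portions); 10 1‑(5,7‑dihydroxy‑2,2‑dimethyl‑2H‑chromen‑8‑yl)butan‑1‑one (1.2 equiv)
Product: 12 target, via methylene triketone 11 (not isolated)
Conditions: MeCN, 55–60 °C, N2, 1–3 h; then cold 1 M HCl, EtOAc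
Reagents that add atoms: none
Why: Thermal E1cB loss of Me2NH from the betaine gives the strongly electrophilic 2‑methylene‑1,3‑dione 11, and intermolecular Michael addition of the only free ring carbon (C6) of 10, followed by re‑aromatisation, gives the methylene‑bridged dimer.

**Compound list**
1 | phloroglucinol (benzene‑1,3,5‑triol) | Oc1cc(O)cc(O)c1 | starting material
2 | butanoyl chloride | CCCC(=O)Cl | starting material
3 | 1‑(2,4,6‑trihydroxyphenyl)butan‑1‑one | CCCC(=O)c1c(O)cc(O)cc1O | intermediate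
4 | 2‑butanoyl‑3,5‑dihydroxy‑6,6‑dimethylcyclohexa‑2,4‑dien‑1‑one (butyrylfilicinic acid) | CCCC(=O)C1=C(O)C=C(O)C(C)(C)C1=O | intermediate
5 | 2‑butanoyl‑4‑[(dimethylamino)methyl]‑3,5‑dihydroxy‑6,6‑dimethylcyclohexa‑2,4‑dien‑1‑one | CCCC(=O)C1=C(O)C(CN(C)C)=C(O)C(C)(C)C1=O | intermediate
6 | 1‑{2,6‑dihydroxy‑4‑[tri(propan‑2‑yl)silyloxy]phenyl}butan‑1‑one | CCCC(=O)c1c(O)cc(O[Si](C(C)C)(C(C)C)C(C)C)cc1O | intermediate
7 | 3‑methylbut‑2‑enal | CC(C)=CC=O | starting material
8 | (6Z)‑2‑butanoyl‑3‑hydroxy‑6‑(3‑methylbut‑2‑en‑1‑ylidene)‑5‑[tri(propan‑2‑yl)silyloxy]cyclohexa‑2,4‑dien‑1‑one (not isolated) | CC(C)=C/C=C1\C(=O)C(C(=O)CCC)=C(O)C=C1O[Si](C(C)C)(C(C)C)C(C)C | intermediate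
9 | 1‑{7‑hydroxy‑2,2‑dimethyl‑5‑[tri(propan‑2‑yl)silyloxy]‑2H‑chromen‑8‑yl}butan‑1‑one | CCCC(=O)c1c(O)cc(O[Si](C(C)C)(C(C)C)C(C)C)c2C=CC(C)(C)Oc12 | intermediate
10 | 1‑(5,7‑dihydroxy‑2,2‑dimethyl‑2H‑chromen‑8‑yl)butan‑1‑one | CCCC(=O)c1c(O)cc(O)c2C=CC(C)(C)Oc12 | intermediate
11 | 2‑butanoyl‑3‑hydroxy‑6,6‑dimethyl‑4‑methylidenecyclohex‑2‑ene‑1,5‑dione (not isolated) | CCCC(=O)C1=C(O)C(=C)C(=O)C(C)(C)C1=O | intermediate
12 | 2‑butanoyl‑4‑[(8‑butanoyl‑5,7‑dihydroxy‑2,2‑dimethyl‑2H‑chromen‑6‑yl)methyl]‑3,5‑dihydroxy‑6,6‑dimethylcyclohexa‑2,4‑dien‑1‑one | CCCC(=O)C1=C(O)C(Cc2c(O)c3c(c(C(=O)CCC)c2O)OC(C)(C)C=C3)=C(O)C(C)(C)C1=O | target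

**Step count and risks**
Total steps: 7. Longest linear sequence: 5 steps (steps 1, 4, 5, 6, 7; 1 → 3 → 6 → 9 → 10 → 12). The other branch is steps 1, 2, 3, 7.

Step 2 (gem‑dimethylation) is risky because mono‑, 3,5‑di‑ and trimethylated products compete, so the yield is moderate at best. The fallback sets out from 3 and comes back at 4. Compound 3 is acylated a second time with 2/AlCl3 to 2,4‑dibutanoylphloroglucinol F1, which has a single free ring carbon. MeI/NaOMe can then only give 2,4‑dibutanoyl‑3,5‑dihydroxy‑6,6‑dimethylcyclohexa‑2,4‑dien‑1‑one F2. Brief warming in about 85 % H2SO4 removes one of the two symmetry‑equivalent butanoyl groups (retro‑Friedel–Crafts/retro‑Claisen deacylation) and returns to 4.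

Step 5 (chromenylation) is risky because the silyl ether may be partly lost, a second pyran may be fused on, or the doubly chelated phenol may condense sluggishly. The fallback sets out from 6 and comes back at 9. Compound 6 is C‑prenylated (prenyl bromide, DBU, THF, 0 °C → rt) to 1‑{2,6‑dihydroxy‑3‑(3‑methylbut‑2‑en‑1‑yl)‑4‑[tri(propan‑2‑yl)silyloxy]phenyl}butan‑1‑one F3. DDQ (1.1 equiv, benzene, 80 °C) then effects oxidative cyclisation through the same ortho‑quinone methide 8 to give 9, so an alkylation/dehydrogenation sequence replaces the aldehyde condensation.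

Step 7 (Michael coupling) is risky because 11 can be trapped by traces of 4 to give the homodimer, can react at the chromene alkene, or the product can scramble by retro‑Michael reaction under basic conditions. The fallback sets out from 10 and comes back at 12, and it also makes step 3 unnecessary because the polarity of the two halves is reversed. Compound 10 is aminomethylated with bis(dimethylamino)methane (dioxane, rt) at its only free carbon to the stable phenolic Mannich base 1‑{6‑[(dimethylamino)methyl]‑5,7‑dihydroxy‑2,2‑dimethyl‑2H‑chromen‑8‑yl}butan‑1‑one F4. Heating F4 with 4 (1.1 equiv, dioxane, 80–90 °C) lets the acidic 4 protonate the amine, which leaves to give the ortho‑quinone methide 8‑butanoyl‑7‑hydroxy‑2,2‑dimethyl‑6‑methylidene‑2H‑chromen‑5(6H)‑one F5 (not isolated). The enolate of 4 adds to F5 in a Michael reaction to give 12.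

**Further compounds**
F1 | step 2 | 1,1'‑(2,4,6‑trihydroxy‑1,3‑phenylene)di(butan‑1‑one) (2,4‑dibutanoylphloroglucinol) | CCCC(=O)c1c(O)cc(O)c(C(=O)CCC)c1O
F2 | step 2 | 2,4‑dibutanoyl‑3,5‑dihydroxy‑6,6‑dimethylcyclohexa‑2,4‑dien‑1‑one | CCCC(=O)C1=C(O)C(C(=O)CCC)=C(O)C(C)(C)C1=O
F3 | step 5 | 1‑{2,6‑dihydroxy‑3‑(3‑methylbut‑2‑en‑1‑yl)‑4‑[tri(propan‑2‑yl)silyloxy]phenyl}butan‑1‑one | CCCC(=O)c1c(O)cc(O[Si](C(C)C)(C(C)C)C(C)C)c(CC=C(C)C)c1O
F4 | step 7 | 1‑{6‑[(dimethylamino)methyl]‑5,7‑dihydroxy‑2,2‑dimethyl‑2H‑chromen‑8‑yl}butan‑1‑one | CCCC(=O)c1c(O)c(CN(C)C)c(O)c2C=CC(C)(C)Oc12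
F5 | step 7 | 8‑butanoyl‑7‑hydroxy‑2,2‑dimethyl‑6‑methylidene‑2H‑chromen‑5(6H)‑one (not isolated) | CCCC(=O)C1=C(O)C(=C)C(=O)C2=C1OC(C)(C)C=C2
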